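The data come from a simulation with constants of no real substance, and the scatter is random.

Start with the rate.

| setting | Tuesday's | Sunday's | flask |
|---|---|---|---|
| left-handed substrate | 0.30 M | 0.30 M | 0.30 M |
| right-handed substrate | 0.30 M | 0.30 M | 0.30 M |
| solid reagent | 0.66 M | 0.66 M | 0.660 M |
| free catalyst | 0.42 mM | 0.42 mM | 0.42 mM |
| racemization catalyst | 0.14 mM | 0.20 mM | 0.27 mM |
| remark | run made earlier | run made earlier |  |
| time |  |  | 4.0 d |

| run | time / d | left-handed product / % | right-handed product / % |
|---|---|---|---|
| Tuesday's | 1.25 | 11.6 | 2.5 |
| Tuesday's | 2.50 | 21.7 | 4.7 |
| Tuesday's | 4.00 | 34.5 | 7.4 |
| Tuesday's | 5.00 | 43.3 | 9.7 |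
| Sunday's | 0.417 | 3.4 | 0.9 |
| Sunday's | 0.833 | 7.0 | 1.3 |
| Sunday's | 2.08 | 18.8 | 4.3 |
| Sunday's | 5.00 | 42.9 | 9.7 |

(readings scatter by 0.3 percentage points)

- left-handed product and right-handed product together, in percent of the left-handed substrate and right-handed substrate charged together, at 4.0 d
- excess of left-handed product over right-handed product in the product at 4.0 d
- whether the exchange between left-handed substrate and right-handed substrate keeps pace with the reaction: how far the product's excess at 4.0 d gets from its value without exchange to its value with instant exchange (above 80% keeps pace, below 20% hardly takes part, else lags behind)

- free catalyst is single-handed; left-handed substrate and right-handed substrate are mirror images of each other, charged as a racemate, each of them at the stated concentration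
- as a solid, counted per litre of solution: solid reagent
- the earlier runs were read with a standard deviation of 0.3 percentage points
- on the list of suspects stand: coupling partner + free catalyst + right-handed substrate -> free catalyst + right-handed product; solid reagent <-> coupling partner; 2 free catalyst <-> resting dimer; left-handed substrate + racemization catalyst <-> right-handed substrate + racemization catalyst; coupling partner -> decomposed reagent; coupling partner + free catalyst + left-handed substrate -> free catalyst + left-handed product
- at the start none of the solid reagent is in solution
- an excess is below zero if the other one leads

I follow the pace J: moles of product of both hands formed per litre per day. Tuesday's run begins at 0.0677 M/d and its last interval reads 0.0666 M/d. That is a factor of 0.984 in pace, as a reading, while the substrates left fall to 47.0% of their charge at 5.00 d. Tuesday's readings look zero-order in the substrates.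

Sunday's run has 1.43 times Tuesday's racemization catalyst, and its average pace up to 5.00 d reads 0.992 times Tuesday's. I find no accumulated slowing in these readings, so I carry the average pace of Tuesday's run:

J = 0.0636 M/d, the product formed per litre per day

J·t = 0.254 M

y = J·t / (both substrates charged) = 42.4%

This amount stands below both charges, the substrates' 0.600 M and the solid reagent's 0.660 M, so neither ends the line at 4.0 d.

The forecast gives 42%, an excess of 64.3%, and an exchange that keeps pace. Its ground: “That suggests the rate is set by the solid reagent dissolving, not by the substrates or the racemization catalyst.”

The flask gives 42.6% and an excess of 64.7%, and the exchange keeps pace, getting 94% of the way to the instant value. At 4.00 d the coupling partner stands at 0.00385 M, made 1.01 times as fast as it is used up. Against J·t = 0.254 M, the flask holds 0.255 M of product, and its solid reagent has lost 0.277 M. Decomposed reagent holds 0.0179 M of that loss, 6.45% of it, and the coupling partner in solution holds the amount above; J counts product, so it is the pace net of both.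

    coupling partner + free catalyst + right-handed substrate → free catalyst + right-handed product (k = 2510 /M²/h)
    solid reagent ⇌ coupling partner, rate k2*(cs2 - [coupling partner]) while solid is left; crystals form when [coupling partner] > cs2 (solubility = 37.0 mM, k = 0.0849 /h)
    2 free catalyst ⇌ resting dimer (K = 1060 /M, k = 350 /M/h)
    left-handed substrate + racemization catalyst ⇌ right-handed substrate + racemization catalyst, rate k4*[racemization catalyst]*[left-handed substrate] forward; the back reaction follows from the equilibrium constant (k = 558 /M/h)
    coupling partner → decomposed reagent (k = 0.0624 /h)
    coupling partner + free catalyst + left-handed substrate → free catalyst + left-handed product (k = 12000 /M²/h)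

In a second flask, the same but with 0.17 M of solid reagent, that charge divided by J gives an estimated 2.67 d, and the charge itself caps y at 28.3%. The computed flask gives 26.7%, with 0% of the solid reagent left, the limiting reagent there, and 0.00997 M of decomposed reagent.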